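**Retrosynthetic overview**
1. Ring atoms are numbered O1, C2 (4-hydroxy-3-methoxyphenyl), C3 (C9H2OH), C4 (carbinol C7′ with the catechol ring), C5. The strategy rests on C5 being a bare CH2 between O1 and C4 of the tetrahydrofuran, with C4–C7′(OH)–aryl at the oxidation level of a hydrated aryl alkyne.
2. Target ⇒ all-trans 4-aroyltetrahydrofuran ketone (benzyl ether hydrogenolysis, pivalate methanolysis and C7′ ketone reduction, read backwards).
3. Ketone ⇒ anti homopropargylic alcohol + formaldehyde: one CH2O supplies C5 and forms O1–C5 and C5–C4 in an oxocarbenium–alkyne (Prins) cyclisation, and the vinyl cation at C7′, stabilised by the catechol-derived ring, is hydrated. This closes the only ring built in the route.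
4. Homopropargylic alcohol ⇒ O-pivaloylvanillin + (S)-propargylic mesylate (C2–C3 bond and both stereocentres by allenylzinc SE2′ addition).
5. Mesylate ⇒ ynone (asymmetric transfer hydrogenation) ⇒ 3,4-bis(benzyloxy)phenylacetylene + benzyloxyacetic Weinreb amide; the aromatic rings are bought.

Key step: step 7

Remark on the chemistry: formaldehyde is delivered from paraformaldehyde.

**Step 1**
Reactants: 1 3,4-bis(benzyloxy)benzaldehyde
Product: 2 1,2-bis(benzyloxy)-4-ethynylbenzene
Conditions: dimethyl (1-diazo-2-oxopropyl)phosphonate, K2CO3, MeOH/THF, 0 °C → rt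
Reagents that add atoms: dimethyl (1-diazo-2-oxopropyl)phosphonate, CC(=O)C(=[N+]=[N-])P(=O)(OC)OC
Why: Ohira–Bestmann homologation of a non-enolisable aryl aldehyde should give the terminal alkyne under carbonate/methanol conditions that leave the benzyl ethers untouched.

**Step 2**
Reactants: 2 1,2-bis(benzyloxy)-4-ethynylbenzene, 3 2-(benzyloxy)-N-methoxy-N-methylacetamide
Product: 5 1-(benzyloxy)-4-[3,4-bis(benzyloxy)phenyl]but-3-yn-2-one, via lithium acetylide 4 (not isolated)
Conditions: n-BuLi, THF, −78 °C; then 3, −78 → 0 °C; aq. NH4Cl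
Reagents that add atoms: none
Why: Weinreb ketone synthesis, in which the lithium acetylide adds once to the amide and the chelated tetrahedral adduct collapses to the ynone only on work-up, so over-addition is not expected.

**Step 3**
Reactants: 5 1-(benzyloxy)-4-[3,4-bis(benzyloxy)phenyl]but-3-yn-2-one
Product: 6 (2S)-1-(benzyloxy)-4-[3,4-bis(benzyloxy)phenyl]but-3-yn-2-ol
Conditions: RuCl[(R,R)-TsDPEN](p-cymene) (2 mol%), KOH (2.5 mol%), i-PrOH, rt
Reagents that add atoms: none
Why: Noyori asymmetric transfer hydrogenation of an alkynyl ketone, in which the alkyne takes the place of the aryl group in the transition state, so the (R,R)-ligand should deliver hydride to the face that gives the (S)-carbinol (CH2OBn outranks the alkynyl group in the descriptor); this centre later becomes C3.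

**Step 4**
Reactants: 6 (2S)-1-(benzyloxy)-4-[3,4-bis(benzyloxy)phenyl]but-3-yn-2-ol
Product: 7 (2S)-1-(benzyloxy)-4-[3,4-bis(benzyloxy)phenyl]but-3-yn-2-yl methanesulfonate
Conditions: MsCl, Et3N, CH2Cl2, −78 → −40 °C; used crude at once
Reagents that add atoms: methanesulfonyl chloride, CS(=O)(=O)Cl
Why: O-sulfonylation does not touch the C–O bond, so the configuration is retained, and the cold, immediate use limits ionisation of the aryl-conjugated propargylic mesylate.

**Step 5**
Reactants: 8 vanillin
Product: 9 4-formyl-2-methoxyphenyl pivalate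
Conditions: PivCl, Et3N, DMAP (cat.), CH2Cl2, 0 °C → rt
Reagents that add atoms: pivaloyl chloride, CC(C)(C)C(=O)Cl
Why: Acylation of the phenol gives a hindered aryl ester that tolerates Et2Zn and Me3SiOTf and lowers the donor power of the guaiacyl ring for the later acid step.

**Step 6**
Reactants: 7 (2S)-1-(benzyloxy)-4-[3,4-bis(benzyloxy)phenyl]but-3-yn-2-yl methanesulfonate, 9 4-formyl-2-methoxyphenyl pivalate
Product: 11 4-[(1S,2R)-2-(benzyloxymethyl)-4-[3,4-bis(benzyloxy)phenyl]-1-hydroxybut-3-yn-1-yl]-2-methoxyphenyl pivalate, via allenylzinc 10 (not isolated)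
Conditions: Pd(OAc)2 (5 mol%), PPh3 (5 mol%), Et2Zn (3 equiv), THF, −78 → −20 °C; aq. NH4Cl
Reagents that add atoms: none
Why: Palladium-catalysed umpolung propargylation, in which zerovalent palladium (from Pd(OAc)2, PPh3 and Et2Zn) displaces the mesylate anti-SN2′, transmetalation gives the (P)-allenylzinc 10, and SE2′ addition to 9 through a cyclic transition state with the aldehyde aryl group on the side of the allenyl hydrogen forms the new bond on the face opposite the departed mesylate, so the (S)-mesylate should give the (R) centre (future C3) and the anti (S) carbinol (future C2).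

**Step 7**
Reactants: 11 4-[(1S,2R)-2-(benzyloxymethyl)-4-[3,4-bis(benzyloxy)phenyl]-1-hydroxybut-3-yn-1-yl]-2-methoxyphenyl pivalate, 12 formaldehyde (as paraformaldehyde)
Product: 15 4-[(2S,3R,4S)-4-[3,4-bis(benzyloxy)benzoyl]-3-(benzyloxymethyl)oxolan-2-yl]-2-methoxyphenyl pivalate, via silyl enol ether 13 (not isolated), via C4-epimeric ketone 14 (not isolated)
Conditions: (CH2O)n (3 equiv), Me3SiOTf (2.5 equiv), CH2Cl2, −78 → −20 °C; sat. aq. NaHCO3; then DBU (cat.), CH2Cl2, rt
Reagents that add atoms: none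
Why: Me3SiOTf silylates the hydroxyl of 11 and activates formaldehyde, loss of (Me3Si)2O gives the O1=C5 oxocarbenium ion, the aryl alkyne attacks it through its proximal carbon C4 (C4–C5 bond), and the linear vinyl cation at C7′ is captured by the siloxane oxygen released in the condensation to give silyl enol ether 13, which hydrolyses to the ketone; the ketone oxygen is thus the formaldehyde oxygen and no external water is needed in the balance. The closest known reaction type is the Me3SiOTf-mediated alkyne Prins cyclisation of aryl-substituted homopropargylic alcohols with aldehydes that ends in hydration of the vinyl cation to 3-aroyltetrahydrofurans. The tetrahydrofuran ring closes in the 5-exo-dig mode at the alkyne (endo at the oxocarbenium ion). C4 is the only new stereocentre and is set by protonation of the enol: protonation anti to the C3 substituent may first give the 3,4-cis ketone 14, and DBU equilibration through the enolate should place the aroyl group trans to the C3 benzyloxymethyl group, C3 being the controlling element. The step needs exo rather than 6-endo closure, which the 3,4-bis(benzyloxy)phenyl ring secures by stabilising positive charge at C7′ (this also disfavours the 2-oxonia-Cope pathway, which needs bonding to C7′), and it needs retention at C2, which the pivalate secures by keeping the benzylic C2–O1 bond from ionising.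

**Step 8**
Reactants: 15 4-[(2S,3R,4S)-4-[3,4-bis(benzyloxy)benzoyl]-3-(benzyloxymethyl)oxolan-2-yl]-2-methoxyphenyl pivalate
Product: 16 4-[(2S,3R,4S)-3-(benzyloxymethyl)-4-[(R)-[3,4-bis(benzyloxy)phenyl](hydroxy)methyl]oxolan-2-yl]-2-methoxyphenyl pivalate
Conditions: (S)-2-methyl-CBS-oxazaborolidine (20 mol%), BH3·SMe2, THF, −30 °C; MeOH quench
Reagents that add atoms: none
Why: Corey–Bakshi–Shibata reduction with the aryl group as the large substituent should give the (R)-carbinol at C7′, and this is matched with the Felkin–Anh preference of the ketone (hydride anti to C3, the larger α-substituent, with C5 next to the carbonyl oxygen), while the aryl pivalate and benzyl ethers are inert to borane at this temperature.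

**Step 9**
Reactants: 16 4-[(2S,3R,4S)-3-(benzyloxymethyl)-4-[(R)-[3,4-bis(benzyloxy)phenyl](hydroxy)methyl]oxolan-2-yl]-2-methoxyphenyl pivalate
Product: 17 4-[(2S,3R,4S)-3-(benzyloxymethyl)-4-[(R)-[3,4-bis(benzyloxy)phenyl](hydroxy)methyl]oxolan-2-yl]-2-methoxyphenol
Conditions: K2CO3 (1.5 equiv), MeOH/THF, rt, argon; aq. NH4Cl
Reagents that add atoms: none
Why: Base-mediated methanolysis (transesterification) of an aryl ester, with phenoxide as the leaving group, should free the guaiacyl phenol without affecting the benzyl ethers, the benzylic alcohol or any stereocentre.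

**Step 10**
Reactants: 17 4-[(2S,3R,4S)-3-(benzyloxymethyl)-4-[(R)-[3,4-bis(benzyloxy)phenyl](hydroxy)methyl]oxolan-2-yl]-2-methoxyphenol
Product: 18 4-[(R)-hydroxy[(3S,4R,5S)-4-(hydroxymethyl)-5-(4-hydroxy-3-methoxyphenyl)oxolan-3-yl]methyl]benzene-1,2-diol
Conditions: H2 (1 atm), 10% Pd/C, EtOAc/MeOH, rt; stopped after uptake of three equivalents
Reagents that add atoms: none
Why: Hydrogenolysis of the two aryl benzyl ethers and the primary benzyl ether over palladium on carbon under neutral conditions should release the catechol and C9–OH, the unactivated benzylic C7′–OH and C2–O1 bonds reacting more slowly in the absence of acid.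

**Compound list**
1 | 3,4-bis(benzyloxy)benzaldehyde | O=Cc1ccc(OCc2ccccc2)c(OCc2ccccc2)c1 | starting material
2 | 1,2-bis(benzyloxy)-4-ethynylbenzene | C#Cc1ccc(OCc2ccccc2)c(OCc2ccccc2)c1 | intermediate
3 | 2-(benzyloxy)-N-methoxy-N-methylacetamide | CON(C)C(=O)COCc1ccccc1 | starting material
4 | lithium [3,4-bis(benzyloxy)phenyl]acetylide (formed in the flask, not isolated) | [Li]C#Cc1ccc(OCc2ccccc2)c(OCc2ccccc2)c1 | intermediate
5 | 1-(benzyloxy)-4-[3,4-bis(benzyloxy)phenyl]but-3-yn-2-one | O=C(COCc1ccccc1)C#Cc1ccc(OCc2ccccc2)c(OCc2ccccc2)c1 | intermediate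
6 | (2S)-1-(benzyloxy)-4-[3,4-bis(benzyloxy)phenyl]but-3-yn-2-ol | O[C@H](COCc1ccccc1)C#Cc1ccc(OCc2ccccc2)c(OCc2ccccc2)c1 | intermediate
7 | (2S)-1-(benzyloxy)-4-[3,4-bis(benzyloxy)phenyl]but-3-yn-2-yl methanesulfonate | CS(=O)(=O)O[C@H](COCc1ccccc1)C#Cc1ccc(OCc2ccccc2)c(OCc2ccccc2)c1 | intermediate
8 | vanillin (4-hydroxy-3-methoxybenzaldehyde) | COc1cc(C=O)ccc1O | starting material
9 | 4-formyl-2-methoxyphenyl pivalate (O-pivaloylvanillin) | COc1cc(C=O)ccc1OC(=O)C(C)(C)C | intermediate
10 | (P)-[4-(benzyloxy)-1-[3,4-bis(benzyloxy)phenyl]buta-1,2-dien-1-yl](ethyl)zinc (formed in the flask, not isolated; the axial configuration is given in the name only) | CC[Zn]C(=C=CCOCc1ccccc1)c1ccc(OCc2ccccc2)c(OCc2ccccc2)c1 | intermediate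
11 | 4-[(1S,2R)-2-(benzyloxymethyl)-4-[3,4-bis(benzyloxy)phenyl]-1-hydroxybut-3-yn-1-yl]-2-methoxyphenyl pivalate (anti) | COc1cc([C@@H](O)[C@@H](COCc2ccccc2)C#Cc2ccc(OCc3ccccc3)c(OCc3ccccc3)c2)ccc1OC(=O)C(C)(C)C | intermediate
12 | formaldehyde (used as paraformaldehyde) | C=O | starting material
13 | 4-[(2S,3R)-3-(benzyloxymethyl)-4-[[3,4-bis(benzyloxy)phenyl](trimethylsilyloxy)methylidene]oxolan-2-yl]-2-methoxyphenyl pivalate (silyl enol ether, formed in the flask, not isolated) | COc1cc([C@H]2OCC(=C(O[Si](C)(C)C)c3ccc(OCc4ccccc4)c(OCc4ccccc4)c3)[C@@H]2COCc5ccccc5)ccc1OC(=O)C(C)(C)C | intermediate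
14 | 4-[(2S,3R,4R)-4-[3,4-bis(benzyloxy)benzoyl]-3-(benzyloxymethyl)oxolan-2-yl]-2-methoxyphenyl pivalate (3,4-cis ketone, not isolated) | COc1cc([C@H]2OC[C@H](C(=O)c3ccc(OCc4ccccc4)c(OCc4ccccc4)c3)[C@@H]2COCc5ccccc5)ccc1OC(=O)C(C)(C)C | intermediate
15 | 4-[(2S,3R,4S)-4-[3,4-bis(benzyloxy)benzoyl]-3-(benzyloxymethyl)oxolan-2-yl]-2-methoxyphenyl pivalate (all-trans ketone) | COc1cc([C@H]2OC[C@@H](C(=O)c3ccc(OCc4ccccc4)c(OCc4ccccc4)c3)[C@@H]2COCc5ccccc5)ccc1OC(=O)C(C)(C)C | intermediate
16 | 4-[(2S,3R,4S)-3-(benzyloxymethyl)-4-[(R)-[3,4-bis(benzyloxy)phenyl](hydroxy)methyl]oxolan-2-yl]-2-methoxyphenyl pivalate | COc1cc([C@H]2OC[C@@H]([C@@H](O)c3ccc(OCc4ccccc4)c(OCc4ccccc4)c3)[C@@H]2COCc5ccccc5)ccc1OC(=O)C(C)(C)C | intermediate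
17 | 4-[(2S,3R,4S)-3-(benzyloxymethyl)-4-[(R)-[3,4-bis(benzyloxy)phenyl](hydroxy)methyl]oxolan-2-yl]-2-methoxyphenol | COc1cc([C@H]2OC[C@@H]([C@@H](O)c3ccc(OCc4ccccc4)c(OCc4ccccc4)c3)[C@@H]2COCc5ccccc5)ccc1O | intermediate
18 | 4-[(R)-hydroxy[(3S,4R,5S)-4-(hydroxymethyl)-5-(4-hydroxy-3-methoxyphenyl)oxolan-3-yl]methyl]benzene-1,2-diol (CNP0197133.1) | COc1cc([C@H]2OC[C@@H]([C@@H](O)c3ccc(O)c(O)c3)[C@@H]2CO)ccc1O | target

**Step count and risks**
Total step count: 10. Longest linear sequence: 9 steps (1 → 2 → 5 → 6 → 7 → 11 → 15 → 16 → 17 → 18; step 5 is the side branch).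

Steps most likely to fail:

1. Step 7. The benzylic C2–O bond may ionise, or formaldehyde acetal oligomers may form, before the alkyne engages. An electron-rich ring may capture the oxocarbenium ion or the vinyl cation in a Friedel–Crafts sense, or triflate may capture the vinyl cation to an enol triflate that resists hydrolysis. The fallback sets out from 11 and comes back at 15. The hydroxyl of 11 is alkylated under basic conditions (MeOCH2Cl, i-Pr2NEt, CH2Cl2) to the methoxymethyl ether F1, so that the O1–CH2 bond exists before any acid is present. Catalytic Me3SiOTf with 2,6-di-tert-butyl-4-methylpyridine in CH2Cl2 at −78 °C then ionises this isolated mixed acetal. The same 5-exo-dig closure should follow in the absence of water, paraformaldehyde and stoichiometric triflate, and the Me3SiOMe that is released captures the vinyl cation as the enol methyl ether F2. Dilute aqueous HCl in THF hydrolyses it and DBU equilibrates C4, which gives 15.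

2. Step 6. The aryl-conjugated propargylic mesylate may ionise or racemise before oxidative addition. The aryl group on the zinc-bearing carbon may also erode the anti selectivity or the SE2′ regioselectivity (allenyl carbinol formation). The fallback sets out from 3 and 9 and comes back at 11; it takes the aryl group out of the SE2′ step. Lithium (trimethylsilyl)acetylide acylates 3 to 1-(benzyloxy)-4-(trimethylsilyl)but-3-yn-2-one F3. The same transfer hydrogenation (RuCl[(R,R)-TsDPEN](p-cymene), i-PrOH) should give the (S)-alcohol F4, and MsCl/Et3N gives its mesylate F5, a non-conjugated silyl-capped substrate of the type for which the Pd(OAc)2/PPh3/Et2Zn propargylation is best established. Addition to 9 should give the anti silylalkyne adduct F6. Bu4NF buffered with AcOH removes the silyl group to the terminal alkyne F7, and Sonogashira coupling with 4-iodo-1,2-bis(benzyloxy)benzene (PdCl2(PPh3)2, CuI, Et3N, THF) gives 11.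

3. Step 10. Over-reduction may occur: hydrogenolysis of the electron-rich benzylic C7′–OH or of the benzylic C2–O1 bond may compete while the slow primary benzyl ether is being removed. The fallback sets out from 15 and comes back at 18; it removes the benzyl groups before the benzylic alcohol exists. Hydrogenolysis of 15 (H2, 10% Pd/C, EtOAc) is carried out at the ketone stage, where C7′ is a carbonyl group and the C2–O1 bond is deactivated by the pivalate, and should give the debenzylated ketone F8. Asymmetric transfer hydrogenation (RuCl[(R,R)-TsDPEN](p-cymene), HCO2H/Et3N), which tolerates free phenols and alcohols, should then set the (R)-carbinol and give the pivalate-protected tetrol F9. Methanolysis (K2CO3, degassed MeOH) gives 18.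

**Further compounds**
F1 | step 7 | 4-[(1S,2R)-2-(benzyloxymethyl)-4-[3,4-bis(benzyloxy)phenyl]-1-(methoxymethoxy)but-3-yn-1-yl]-2-methoxyphenyl pivalate | COc1cc([C@@H](OCOC)[C@@H](COCc2ccccc2)C#Cc2ccc(OCc3ccccc3)c(OCc3ccccc3)c2)ccc1OC(=O)C(C)(C)C
F2 | step 7 | 4-[(2S,3R)-3-(benzyloxymethyl)-4-[[3,4-bis(benzyloxy)phenyl](methoxy)methylidene]oxolan-2-yl]-2-methoxyphenyl pivalate | COc1cc([C@H]2OCC(=C(OC)c3ccc(OCc4ccccc4)c(OCc4ccccc4)c3)[C@@H]2COCc5ccccc5)ccc1OC(=O)C(C)(C)C
F3 | step 6 | 1-(benzyloxy)-4-(trimethylsilyl)but-3-yn-2-one | C[Si](C)(C)C#CC(=O)COCc1ccccc1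
F4 | step 6 | (2S)-1-(benzyloxy)-4-(trimethylsilyl)but-3-yn-2-ol | O[C@H](COCc1ccccc1)C#C[Si](C)(C)C
F5 | step 6 | (2S)-1-(benzyloxy)-4-(trimethylsilyl)but-3-yn-2-yl methanesulfonate | CS(=O)(=O)O[C@H](COCc1ccccc1)C#C[Si](C)(C)C
F6 | step 6 | 4-[(1S,2R)-2-(benzyloxymethyl)-1-hydroxy-4-(trimethylsilyl)but-3-yn-1-yl]-2-methoxyphenyl pivalate | COc1cc([C@@H](O)[C@@H](COCc2ccccc2)C#C[Si](C)(C)C)ccc1OC(=O)C(C)(C)C
F7 | step 6 | 4-[(1S,2R)-2-(benzyloxymethyl)-1-hydroxybut-3-yn-1-yl]-2-methoxyphenyl pivalate | COc1cc([C@@H](O)[C@@H](COCc2ccccc2)C#C)ccc1OC(=O)C(C)(C)C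
F8 | step 10 | 4-[(2S,3R,4S)-4-(3,4-dihydroxybenzoyl)-3-(hydroxymethyl)oxolan-2-yl]-2-methoxyphenyl pivalate | COc1cc([C@H]2OC[C@@H](C(=O)c3ccc(O)c(O)c3)[C@@H]2CO)ccc1OC(=O)C(C)(C)C
F9 | step 10 | 4-[(2S,3R,4S)-4-[(R)-(3,4-dihydroxyphenyl)(hydroxy)methyl]-3-(hydroxymethyl)oxolan-2-yl]-2-methoxyphenyl pivalate | COc1cc([C@H]2OC[C@@H]([C@@H](O)c3ccc(O)c(O)c3)[C@@H]2CO)ccc1OC(=O)C(C)(C)C
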